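A direct plan would C-aroylate the lithium phenoxide–enolate dianion of chromene methyl ketone A1 with the O-silylated 3-prenylbenzoyl chloride A2, then remove the silyl group.
Its three weakest parts would be the following.
- The redox detour to A1: the pyran would be closed as chromanone A3, then the carbonyl removed, the ring acetylated and the alkene restored. This would add length but no complexity.
- The ortho C-prenylation of a phenoxide to bromophenol A4 (precursor of A2): O-alkylation, dialkylation and chroman formation would compete.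
- The dianion aroylation itself: O-acylation, double acylation and silyl loss would compete under three equivalents of strong base.

The β-diketone is cut between the chromene-side carbonyl carbon and the central CH2, which is traced to a one-carbon sulfoxonium linchpin. The key step exploits the ortho pair C7–OH/C6–C=O of the chromene benzene ring (ring A), present as OH/CHO in a salicylaldehyde: the phenol guides Rh(III) into the formyl C–H bond, and the aroyl carbene from a sulfoxonium ylide of the other ring (ring B) inserts there. One operation gives the free 2-hydroxyaryl β-diketone with no enolate, acid chloride or phenol protection. Bromine in the purchased aldehyde encodes the linear fusion, so the pyran closes after the coupling by one oxidation. The ring-B ether protects, then becomes the prenyl group by Claisen rearrangement, replacing phenoxide C-alkylation.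

Key step: step 5

Assumption: the target has no stereocentre and no stereogenic alkene, so it is achiral and "single enantiomer" means the constitution as drawn. β-Diketones are written in the diketo form although they should exist largely as chelated enols.

Step 1
Reactants: 1 5-bromo-2,4-dihydroxybenzaldehyde; 2 prenylboronic acid pinacol ester [4,4,5,5-tetramethyl-2-(3-methylbut-2-en-1-yl)-1,3,2-dioxaborolane]
Product: 3 2,4-dihydroxy-5-(3-methylbut-2-en-1-yl)benzaldehyde
Conditions: Pd-PEPPSI-IPent (2 mol %), 5 M aq. KOH (4 equiv), THF, 70 °C; aq. citric acid work-up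
Reagents that add atoms: prenylboronic acid pinacol ester (2), CC(C)=CCB1OC(C)(C)C(C)(C)O1
Why: Suzuki–Miyaura allyl–aryl coupling, in which bulky NHC–Pd catalysts are known to transfer 3,3-disubstituted allylboronates through the unsubstituted α-carbon, so the linear prenyl group should enter exactly at the bromine-bearing C5 (para to the 2-OH), while the phenoxide-deactivated aldehyde should be inert to aqueous base.

Step 2
Reactants: 4 methyl 4-hydroxybenzoate; 5 3-chloro-3-methylbut-1-yne
Product: 6 methyl 4-[(2-methylbut-3-yn-2-yl)oxy]benzoate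
Conditions: CuCl2·2H2O (1 mol %), DBU, MeCN, 0 °C
Reagents that add atoms: 3-chloro-3-methylbut-1-yne (5), C#CC(C)(C)Cl
Why: Copper-catalysed O-propargylation of a phenol with a tertiary propargylic chloride, a reaction that works best with electron-poor phenols, should give the tertiary ether without C-alkylation and leave the methyl ester untouched.

Step 3
Reactants: 6 methyl 4-[(2-methylbut-3-yn-2-yl)oxy]benzoate
Product: 7 methyl 4-[(2-methylbut-3-en-2-yl)oxy]benzoate
Conditions: H2 (1 atm), Lindlar catalyst, quinoline, EtOAc, rt
Reagents that add atoms: none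
Why: Lindlar semihydrogenation should stop at the vinyl group because the poisoned palladium surface releases the alkene, and it is placed before sulfur enters the molecule so that the catalyst is not poisoned further.

Step 4
Reactants: 7 methyl 4-[(2-methylbut-3-en-2-yl)oxy]benzoate; 8 trimethylsulfoxonium iodide
Product: 10 2-[dimethyl(oxo)-λ6-sulfanylidene]-1-{4-[(2-methylbut-3-en-2-yl)oxy]phenyl}ethan-1-one, via dimethylsulfoxonium methylide 9 (not isolated)
Conditions: 8 (3 equiv), KOtBu (3 equiv), THF, reflux; then 7, 0 °C → reflux
Reagents that add atoms: trimethylsulfoxonium iodide (8), C[S+](C)(C)=O.[I-]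
Why: Acylation of the Corey–Chaykovsky ylide 9 by an ester proceeds by addition–elimination with loss of methoxide, and the acidic β-keto sulfoxonium salt is deprotonated at once to the stabilised ylide 10, which should not react further; the tertiary allyl ether is base-stable.

Step 5
Reactants: 3 2,4-dihydroxy-5-(3-methylbut-2-en-1-yl)benzaldehyde; 10 2-[dimethyl(oxo)-λ6-sulfanylidene]-1-{4-[(2-methylbut-3-en-2-yl)oxy]phenyl}ethan-1-one
Product: 11 1-[2,4-dihydroxy-5-(3-methylbut-2-en-1-yl)phenyl]-3-{4-[(2-methylbut-3-en-2-yl)oxy]phenyl}propane-1,3-dione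
Conditions: [Cp*RhCl2]2 (2.5 mol %), AgOAc (10 mol %), NaOAc (0.3 equiv), 1,2-dichloroethane, 60 °C; 10 added slowly
Reagents that add atoms: none
Why: Acetate exchange should bind Cp*Rh(III) to the C2 phenoxide of 3 and cleave the neighbouring formyl C–H bond by concerted metalation–deprotonation to a five-membered acyl rhodacycle; ylide 10 then binds through carbon and loses DMSO to a rhodium carbene, the acyl group migrates to the carbene carbon, and protonolysis by acetic acid releases 11 and the catalyst. The closest known reaction type is the Rh(III)-catalysed coupling of salicylaldehydes with β-keto sulfoxonium ylides or diazo ketones, which passes through exactly this kind of 2-hydroxyaryl β-diketone on its way to chromones. The step closes no ring and sets no stereocentre; the bond formed is ring-A C(=O)–CH2. It needs site selectivity for the formyl C–H over aryl C–H bonds, over O–H insertion at the 4-OH and over the alkenes; this rests on the 2-OH/CHO pair, the only site that can form a five-membered metallacycle, and on the trisubstituted prenyl alkene and the neopentyl-type vinyl group being poor ligands. The step must also stop before cyclodehydration, which the acetate buffer, the absence of a strong acid additive and the moderate temperature should secure, since the chelated enol needs acid and heat to close. Slow addition of 10 should suppress its self-coupling, and 60 °C lies below the onset of the ring-B Claisen rearrangement.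

Step 6
Reactants: 11 1-[2,4-dihydroxy-5-(3-methylbut-2-en-1-yl)phenyl]-3-{4-[(2-methylbut-3-en-2-yl)oxy]phenyl}propane-1,3-dione
Product: 13 1-(7-hydroxy-2,2-dimethyl-2H-chromen-6-yl)-3-{4-[(2-methylbut-3-en-2-yl)oxy]phenyl}propane-1,3-dione, via vinyl ortho-quinone methide 12 (not isolated)
Conditions: DDQ (1.05 equiv), 1,4-dioxane, rt → 50 °C
Reagents that add atoms: none
Why: DDQ oxidative cyclisation of an o-prenylphenol, in which hydride abstraction from the benzylic CH2 (cation stabilised by the ortho 4-OH and the para 2-OH) and loss of the 4-OH proton should give 12, which closes the pyran by oxa-6π electrocyclisation (O1–C2 bond), while ring B offers neither a free phenol nor a benzylic or allylic C–H bond.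

Step 7
Reactants: 13 1-(7-hydroxy-2,2-dimethyl-2H-chromen-6-yl)-3-{4-[(2-methylbut-3-en-2-yl)oxy]phenyl}propane-1,3-dione
Product: 15 Glyinflanin C, via 6-prenylcyclohexa-2,4-dienone 14 (not isolated)
Conditions: o-xylene (0.05 M), BHT (cat.), 130 °C, argon
Reagents that add atoms: none
Why: Aromatic Claisen rearrangement, whose [3,3] shift inverts the 1,1-dimethylallyl unit so that the linear prenyl group arrives at the ortho carbon (the two ortho positions of ring B are equivalent), and tautomerisation of 14 frees the 4-OH under neutral, reagent-free conditions that should spare the chromene and the chelated β-diketone.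

Compound list
1 | 5-bromo-2,4-dihydroxybenzaldehyde | O=Cc1cc(Br)c(O)cc1O | starting material
2 | prenylboronic acid pinacol ester [4,4,5,5-tetramethyl-2-(3-methylbut-2-en-1-yl)-1,3,2-dioxaborolane] | CC(C)=CCB1OC(C)(C)C(C)(C)O1 | starting material
3 | 2,4-dihydroxy-5-(3-methylbut-2-en-1-yl)benzaldehyde | CC(C)=CCc1cc(C=O)c(O)cc1O | intermediate
4 | methyl 4-hydroxybenzoate | COC(=O)c1ccc(O)cc1 | starting material
5 | 3-chloro-3-methylbut-1-yne | C#CC(C)(C)Cl | starting material
6 | methyl 4-[(2-methylbut-3-yn-2-yl)oxy]benzoate | COC(=O)c1ccc(OC(C)(C)C#C)cc1 | intermediate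
7 | methyl 4-[(2-methylbut-3-en-2-yl)oxy]benzoate | COC(=O)c1ccc(OC(C)(C)C=C)cc1 | intermediate
8 | trimethylsulfoxonium iodide | C[S+](C)(C)=O.[I-] | starting material
9 | dimethylsulfoxonium methylide | C=S(C)(C)=O | intermediate
10 | 2-[dimethyl(oxo)-λ6-sulfanylidene]-1-{4-[(2-methylbut-3-en-2-yl)oxy]phenyl}ethan-1-one | CS(C)(=O)=CC(=O)c1ccc(OC(C)(C)C=C)cc1 | intermediate
11 | 1-[2,4-dihydroxy-5-(3-methylbut-2-en-1-yl)phenyl]-3-{4-[(2-methylbut-3-en-2-yl)oxy]phenyl}propane-1,3-dione | CC(C)=CCc1cc(C(=O)CC(=O)c2ccc(OC(C)(C)C=C)cc2)c(O)cc1O | intermediate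
12 | 1-[(3Z)-6-hydroxy-3-(3-methylbut-2-en-1-ylidene)-4-oxocyclohexa-1,5-dien-1-yl]-3-{4-[(2-methylbut-3-en-2-yl)oxy]phenyl}propane-1,3-dione (vinyl ortho-quinone methide, vinyl group cis to the ring C=O) | CC(C)=C/C=C1/C=C(C(=O)CC(=O)c2ccc(OC(C)(C)C=C)cc2)C(O)=CC1=O | intermediate
13 | 1-(7-hydroxy-2,2-dimethyl-2H-chromen-6-yl)-3-{4-[(2-methylbut-3-en-2-yl)oxy]phenyl}propane-1,3-dione | C=CC(C)(C)Oc1ccc(cc1)C(=O)CC(=O)c1cc2C=CC(C)(C)Oc2cc1O | intermediate
14 | 1-(7-hydroxy-2,2-dimethyl-2H-chromen-6-yl)-3-[3-(3-methylbut-2-en-1-yl)-4-oxocyclohexa-1,5-dien-1-yl]propane-1,3-dione (racemic, transient sp3 carbon) | CC(C)=CCC1C=C(C(=O)CC(=O)c2cc3C=CC(C)(C)Oc3cc2O)C=CC1=O | intermediate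
15 | Glyinflanin C, 1-[4-hydroxy-3-(3-methylbut-2-en-1-yl)phenyl]-3-(7-hydroxy-2,2-dimethyl-2H-chromen-6-yl)propane-1,3-dione | CC(C)=CCc1cc(C(=O)CC(=O)c2cc3c(cc2O)OC(C)(C)C=C3)ccc1O | target

Total steps: 7. Longest linear sequence: 6 (steps 2, 3, 4, 5, 6, 7).

Steps most likely to fail

Step 5 (key step).
- What may go wrong: cyclodehydration of the product under the reaction conditions, sequestration of the catalyst by chelation to the β-diketonate, uncatalysed O-alkylation of the acidic 4-OH by the protonated ylide, and self-coupling of the ylide.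
- Fallback: aldol addition and oxidation in place of C–H functionalisation, from 3 and 10 back to 11.
- Reductive desulfurisation of 10 (Zn, AcOH, rt) would give the methyl ketone 1-{4-[(2-methylbut-3-en-2-yl)oxy]phenyl}ethan-1-one F1.
- Silylation of 3 (TBSCl, imidazole, DMF) would give 2,4-bis[(tert-butyldimethylsilyl)oxy]-5-(3-methylbut-2-en-1-yl)benzaldehyde F2.
- The lithium enolate of F1 (LDA, THF, −78 °C) would add to F2 to give the racemic β-hydroxy ketone F3.
- Dess–Martin oxidation would give the bis-silylated β-diketone F4.
- TBAF/AcOH (THF, 0 °C) would free 11.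

Step 6.
- What may go wrong: capture of the oxidised benzylic position by the nucleophilic central carbon of a second molecule, oxidation of the enol, and cyclodehydration promoted by the acidic hydroquinone that builds up.
- Fallback: dehydrative instead of oxidative ring closure, done before the coupling, from 1 back to 13.
- Heck reaction of 1 with 2-methylbut-3-en-2-ol (Pd(OAc)2, P(o-tol)3, NaOAc, DMF, 100 °C) would give (E)-2,4-dihydroxy-5-(3-hydroxy-3-methylbut-1-en-1-yl)benzaldehyde F5.
- PPTS (cat.) in toluene at 60 °C would ionise the tertiary allylic alcohol and close the pyran by oxa-6π electrocyclisation to 7-hydroxy-2,2-dimethyl-2H-chromene-6-carbaldehyde F6.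
- F6 would then be coupled with 10 under the conditions of step 5 to give 13.

Step 1.
- What may go wrong: transfer of the allyl unit through its γ-carbon, protodeboronation in aqueous base, and slow oxidative addition to the electron-rich phenoxide form of the bromide.
- Fallback: allylation followed by cross-metathesis, from 1 back to 3.
- Coupling of 1 with allylboronic acid pinacol ester, whose two allyl termini are equivalent, would give 5-allyl-2,4-dihydroxybenzaldehyde F7.
- Cross-metathesis with 2-methylbut-2-ene (Grubbs second-generation catalyst, CH2Cl2, 40 °C) would turn the allyl group into the prenyl group of 3.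

Further compounds
F1 | step 5 | 1-{4-[(2-methylbut-3-en-2-yl)oxy]phenyl}ethan-1-one | CC(=O)c1ccc(OC(C)(C)C=C)cc1
F2 | step 5 | 2,4-bis[(tert-butyldimethylsilyl)oxy]-5-(3-methylbut-2-en-1-yl)benzaldehyde | CC(C)=CCc1cc(C=O)c(O[Si](C)(C)C(C)(C)C)cc1O[Si](C)(C)C(C)(C)C
F3 | step 5 | 3-{2,4-bis[(tert-butyldimethylsilyl)oxy]-5-(3-methylbut-2-en-1-yl)phenyl}-3-hydroxy-1-{4-[(2-methylbut-3-en-2-yl)oxy]phenyl}propan-1-one (racemic) | CC(C)=CCc1cc(C(O)CC(=O)c2ccc(OC(C)(C)C=C)cc2)c(O[Si](C)(C)C(C)(C)C)cc1O[Si](C)(C)C(C)(C)C
F4 | step 5 | 1-{2,4-bis[(tert-butyldimethylsilyl)oxy]-5-(3-methylbut-2-en-1-yl)phenyl}-3-{4-[(2-methylbut-3-en-2-yl)oxy]phenyl}propane-1,3-dione | CC(C)=CCc1cc(C(=O)CC(=O)c2ccc(OC(C)(C)C=C)cc2)c(O[Si](C)(C)C(C)(C)C)cc1O[Si](C)(C)C(C)(C)C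
F5 | step 6 | (E)-2,4-dihydroxy-5-(3-hydroxy-3-methylbut-1-en-1-yl)benzaldehyde | CC(C)(O)/C=C/c1cc(C=O)c(O)cc1O
F6 | step 6 | 7-hydroxy-2,2-dimethyl-2H-chromene-6-carbaldehyde | CC1(C)C=Cc2cc(C=O)c(O)cc2O1
F7 | step 1 | 5-allyl-2,4-dihydroxybenzaldehyde | C=CCc1cc(C=O)c(O)cc1O
A1 | direct plan | 1-(7-hydroxy-2,2-dimethyl-2H-chromen-6-yl)ethan-1-one | CC(=O)c1cc2c(cc1O)OC(C)(C)C=C2
A2 | direct plan | 4-[(tert-butyldimethylsilyl)oxy]-3-(3-methylbut-2-en-1-yl)benzoyl chloride | CC(C)=CCc1cc(C(=O)Cl)ccc1O[Si](C)(C)C(C)(C)C
A3 | direct plan | 7-hydroxy-2,2-dimethylchroman-4-one | CC1(C)CC(=O)c2ccc(O)cc2O1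
A4 | direct plan | 4-bromo-2-(3-methylbut-2-en-1-yl)phenol | CC(C)=CCc1cc(Br)ccc1O
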